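## Retrosynthetic overview

1. Locants: ring A = C1–C5 and C10 (CMe2 at C4, CH at C5). Ring B = C5–C10 (CHMe at C8, quaternary C9, sp2 C10). The chain C11–C16 runs from C9 to C3 of the lactam, and C13 carries the CH2O group.
2. Enabling feature: the quaternary C9 of ring B lies between C8 and the C10=C1 double bond of ring A, so it is the alpha carbon of a beta,gamma-unsaturated C8 ketone. In addition, the sulfate oxygen on the CH2 group at C13 stands 1,4 to C11, so C11–O and CH2–O can be tied into one seven-membered cyclic sulfate.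
3. Key disconnection C9–C11: the extended lithium dienolate of a 13-carbon bicyclic enone opens a 16-carbon cyclic sulfate that already holds the whole lactam chain. The leaving group stays in the product as the sulfate of the target. C8=O then becomes CHMe by methylenation and hydrogenation.
4. Enone: ring A comes from 3-methylcyclohexenone by conjugate methylation. Ring B is closed second by Michael addition and aldol condensation. C5 is secured by a CBS kinetic resolution.
5. Chain: the lactam ring is made first, C13 is set by Evans alkylation, the two parts are joined by B-alkyl Suzuki–Miyaura coupling, and the temporary sulfate ring is closed last.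

Key step: step 14

Remark on the chemistry: the target is drawn as the free hydrogen sulfate. The sulfate is carried as its lithium salt and protonated only in the last step.

## Route

Step 1
Reactants: 1 3-methylcyclohex-2-en-1-one
Product: 2 [(3,3-dimethylcyclohex-1-en-1-yl)oxy]trimethylsilane
Conditions: MeMgBr, CuBr·SMe2 (5 mol %), TMSCl, DMPU, THF, −78 to −20 °C; Et3N, pentane work-up
Reagents that add atoms: methylmagnesium bromide, C[Mg]Br; chlorotrimethylsilane, C[Si](C)(C)Cl
Why: Copper-catalysed conjugate addition with silyl trapping builds the gem-dimethyl carbon C4 and fixes the enol double bond on the hindered side next to it; no stereocentre is formed.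

Step 2
Reactants: 2 [(3,3-dimethylcyclohex-1-en-1-yl)oxy]trimethylsilane; 3 pent-1-en-3-one
Product: 4 (±)-3,3-dimethyl-2-(3-oxopentyl)cyclohexan-1-one
Conditions: TiCl4 (1.0 equiv), CH2Cl2, −78 °C; aqueous work-up
Reagents that add atoms: none
Why: The Mukaiyama–Michael addition makes the C5–C6 bond regiospecifically at the carbon flanked by CMe2, which a free enolate would not choose; C5 forms as the racemate.

Step 3
Reactants: 4 (±)-3,3-dimethyl-2-(3-oxopentyl)cyclohexan-1-one
Product: 5 (±)-1,5,5-trimethyl-4,4a,5,6,7,8-hexahydronaphthalen-2(3H)-one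
Conditions: KOH, EtOH, reflux
Reagents that add atoms: none
Why: The intramolecular aldol condensation (second half of a Robinson annulation) closes six-membered ring B between the ethyl ketone CH2 and the ring carbonyl, and dehydration gives the only conjugated enone possible.

Step 4
Reactants: 5 (±)-1,5,5-trimethyl-4,4a,5,6,7,8-hexahydronaphthalen-2(3H)-one
Product: 6 (2R,4aS)-1,5,5-trimethyl-2,3,4,4a,5,6,7,8-octahydronaphthalen-2-ol (OH and H-4a on the same face)
Conditions: (S)-2-methyl-CBS-oxazaborolidine (15 mol %), BH3·SMe2 (0.35 equiv), THF, −30 °C, stopped near half conversion; MeOH; chromatography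
Reagents that add atoms: none
Why: Corey–Bakshi–Shibata reduction run as a kinetic resolution: for the (4aS) enantiomer the catalyst's facial preference (R carbinol) coincides with the substrate's own axial hydride attack, so it should be reduced faster, and the alcohol separates easily from the unreduced (4aR) ketone, which fixes C5.

Step 5
Reactants: 6 (2R,4aS)-1,5,5-trimethyl-2,3,4,4a,5,6,7,8-octahydronaphthalen-2-ol
Product: 7 (4aS)-1,5,5-trimethyl-4,4a,5,6,7,8-hexahydronaphthalen-2(3H)-one
Conditions: MnO2, CH2Cl2, rt
Reagents that add atoms: none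
Why: Neutral allylic oxidation returns the enone without enolisation, so the gamma stereocentre C5 is not exposed to acid or base.

Step 6
Reactants: 7 (4aS)-1,5,5-trimethyl-4,4a,5,6,7,8-hexahydronaphthalen-2(3H)-one
Product: 8 trimethyl{[(4aS)-1,5,5-trimethyl-3,4,4a,5,6,7-hexahydronaphthalen-2-yl]oxy}silane
Conditions: TMSOTf, Et3N, CH2Cl2, 0 °C to rt; pentane extraction, filtration through basic alumina
Reagents that add atoms: trimethylsilyl triflate, C[Si](C)(C)OS(=O)(=O)C(F)(F)F
Why: Soft enolisation of a 2-en-1-one gives the heteroannular extended silyl dienol ether, as with steroidal 4-en-3-ones; Et3N takes the accessible axial proton at C1 and not H-5, which is tertiary and shielded by the neighbouring CMe2 group.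

Step 7
Reactants: 9 3-methylbutan-1-amine; 10 2,5-dimethoxy-2,5-dihydrofuran
Product: 11 1-(3-methylbutyl)-1,5-dihydro-2H-pyrrol-2-one
Conditions: 1 M aq. HCl, rt; then NaHCO3
Reagents that add atoms: water, O (the carbonyl oxygen can stem from it)
Why: Acid unmasks cis-butenedial, which condenses with the primary amine and tautomerises to the conjugated pyrrolinone, a known one-step entry to N-alkyl unsaturated gamma-lactams.

Step 8
Reactants: 11 1-(3-methylbutyl)-1,5-dihydro-2H-pyrrol-2-one
Product: 13 3-bromo-1-(3-methylbutyl)-1,5-dihydro-2H-pyrrol-2-one, via dibromolactam 12 (not isolated)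
Conditions: Br2, CH2Cl2, 0 °C; then Et3N, 0 °C to rt
Reagents that add atoms: bromine, BrBr
Why: In this bromination–dehydrobromination the acidic proton at C3 is removed and the bromide at C4 is expelled (E1cB), which leaves the alpha-bromo lactam only.

Step 9
Reactants: 14 (4S)-4-benzyl-1,3-oxazolidin-2-one; 15 pent-4-enoyl chloride
Product: 16 (4S)-4-benzyl-3-(pent-4-enoyl)-1,3-oxazolidin-2-one
Conditions: n-BuLi, THF, −78 °C; then 15
Reagents that add atoms: none
Why: This is the standard N-acylation of the lithiated auxiliary.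

Step 10
Reactants: 16 (4S)-4-benzyl-3-(pent-4-enoyl)-1,3-oxazolidin-2-one; 17 tert-butyl bromoacetate
Product: 18 tert-butyl (3R)-3-{[(4S)-4-benzyl-2-oxo-1,3-oxazolidin-3-yl]carbonyl}hex-5-enoate
Conditions: NaHMDS, THF, −78 °C; then 17, −78 to −40 °C
Reagents that add atoms: none
Why: In the Evans alkylation the chelated Z-enolate is attacked by the activated bromide on the face away from the benzyl group, which sets C13 as R.

Step 11
Reactants: 18 tert-butyl (3R)-3-{[(4S)-4-benzyl-2-oxo-1,3-oxazolidin-3-yl]carbonyl}hex-5-enoate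
Product: 19 (2R)-2-(prop-2-en-1-yl)butane-1,4-diol
Conditions: LiAlH4, THF, 0 °C to rt; aqueous work-up
Reagents that add atoms: none
Why: Hydride reduction of imide and ester together gives the 1,4-diol; the two hydroxyl groups need no differentiation because both end up in the same sulfate ring, and C13 is not enolisable afterwards.

Step 12
Reactants: 19 (2R)-2-(prop-2-en-1-yl)butane-1,4-diol; 13 3-bromo-1-(3-methylbutyl)-1,5-dihydro-2H-pyrrol-2-one
Product: 21 3-[(4R)-6-hydroxy-4-(hydroxymethyl)hexyl]-1-(3-methylbutyl)-1,5-dihydro-2H-pyrrol-2-one, via trisboron adduct 20 (not isolated)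
Conditions: 9-BBN (3.3 equiv), THF, 0 °C to rt; then 13, PdCl2(dppf) (5 mol %), Cs2CO3, DMF/H2O, rt to 45 °C
Reagents that add atoms: none
Why: Hydroboration followed by B-alkyl Suzuki–Miyaura coupling, as known for alpha-halo enones and lactams; two equivalents of 9-BBN are spent on the hydroxyl groups as borinates, which the aqueous base cleaves again.

Step 13
Reactants: 21 3-[(4R)-6-hydroxy-4-(hydroxymethyl)hexyl]-1-(3-methylbutyl)-1,5-dihydro-2H-pyrrol-2-one
Product: 23 3-{3-[(5R)-2,2-dioxido-1,3,2-dioxathiepan-5-yl]propyl}-1-(3-methylbutyl)-1,5-dihydro-2H-pyrrol-2-one, via cyclic sulfite 22 (not isolated)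
Conditions: SOCl2, Et3N, CH2Cl2 (0.02 M), 0 °C; then RuCl3 hydrate (0.5 mol %), NaIO4, MeCN/H2O, 0 °C, 10 min
Reagents that add atoms: thionyl chloride, O=S(Cl)Cl; sodium periodate, [Na+].[O-]I(=O)(=O)=O
Why: Sulfite formation and RuO4 oxidation is the established route to cyclic sulfates, 1,4-diols included; oxidation at sulfur is far faster than attack on the electron-poor lactam alkene, which is why conjugated esters survive the same short treatment.

Step 14
Reactants: 8 trimethyl{[(4aS)-1,5,5-trimethyl-3,4,4a,5,6,7-hexahydronaphthalen-2-yl]oxy}silane; 23 3-{3-[(5R)-2,2-dioxido-1,3,2-dioxathiepan-5-yl]propyl}-1-(3-methylbutyl)-1,5-dihydro-2H-pyrrol-2-one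
Product: 25 lithium (2R)-5-[1-(3-methylbutyl)-2-oxo-2,5-dihydro-1H-pyrrol-3-yl]-2-{2-[(1S,4aS)-1,5,5-trimethyl-2-oxo-1,2,3,4,4a,5,6,7-octahydronaphthalen-1-yl]ethyl}pentyl sulfate, via lithium dienolate 24 (not isolated)
Conditions: 8 (1.5 equiv), MeLi (1.45 equiv), THF, 0 °C, 45 min; then slow addition of 23 (1.0 equiv) in THF/DMPU (6:1), −20 °C to rt
Reagents that add atoms: methyllithium, [Li]C (lithium counter-ion)
Why: Proposed new method: MeLi cleaves the O–Si bond of 8 irreversibly and without any proton source, and the alpha carbon C9 of the resulting extended lithium dienolate 24 (O–C8=C9–C10=C1) opens 23 by SN2 attack at C11, so that one operation forms the C9–C11 bond, the quaternary centre and the deconjugated C1=C10 double bond and also releases the sulfate monoester of the target, which as an anion is inert to a second displacement. The closest known reaction types are the deconjugative alpha-alkylation of extended enone dienolates by primary halides or dialkyl sulfates and the C-alkylation of lithium enolates by cyclic sulfates used as epoxide surrogates; what is new is their combination on a seven-membered sulfate at a fully substituted carbon. No ring is closed in this step; only the temporary dioxathiepane ring is opened. C9 is the only new stereocentre and is controlled by C5: with H-5 axial, attack on the face of H-5 is the axial, chair-like trajectory that meets only H-5 and H-7, and it places the long chain axial and the small methyl group equatorial beside H-1, the arrangement of least allylic strain. The step needs C11 over the CH2O carbon (secured by the branching at C13 next to the latter and by the bulk of the nucleophile), C- over O-alkylation (lithium counter-ion, THF, little DMPU), alpha over gamma attack (innate to extended dienolates) and an untouched H-5 (no equilibration, since stray protonation of 24 occurs at C9 and the beta,gamma-enone so formed is re-ionised at C9). The lactam should survive because 24, kept in excess while 23 is added slowly, is a weaker base than the anion that loss of a ring CH2 proton next to nitrogen would give, and because a 3-alkyl unsaturated lactam is a poor Michael acceptor.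

Step 15
Reactants: 25 lithium sulfate ketone
Product: 26 lithium (2R)-5-[1-(3-methylbutyl)-2-oxo-2,5-dihydro-1H-pyrrol-3-yl]-2-{2-[(1R,4aS)-1,5,5-trimethyl-2-methylidene-1,2,3,4,4a,5,6,7-octahydronaphthalen-1-yl]ethyl}pentyl sulfate
Conditions: Ph3PCH3Br, n-BuLi (4 equiv of ylide), THF/DMPU, 0 to 60 °C; aqueous work-up
Reagents that add atoms: methyltriphenylphosphonium bromide, C[P+](c1ccccc1)(c1ccccc1)c1ccccc1.[Br-]
Why: Wittig methylenation is the usual answer to alpha-quaternary cyclohexanones; the sulfate anion is inert to the ylide, any reversible deprotonation of the lactam is undone on work-up, and no stereocentre is touched.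

Step 16
Reactants: 26 lithium sulfate with exocyclic methylene group
Product: 27 lithium (2R)-5-[1-(3-methylbutyl)-2-oxo-2,5-dihydro-1H-pyrrol-3-yl]-2-{2-[(1R,2R,4aS)-1,2,5,5-tetramethyl-1,2,3,4,4a,5,6,7-octahydronaphthalen-1-yl]ethyl}pentyl sulfate
Conditions: H2 (5 bar), RhCl(PPh3)3 (10 mol %), THF/t-BuOH, rt
Reagents that add atoms: none
Why: In this homogeneous hydrogenation RhCl(PPh3)3 accepts 1,1-disubstituted but not trisubstituted alkenes, so C1=C10 and the lactam alkene stay; hydrogen is delivered to C8 on the face opposite the axial C11 chain at C9, which makes the new methyl group equatorial and cis to that chain (8R).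

Step 17
Reactants: 27 lithium salt of the target
Product: 28 (2R)-5-[1-(3-methylbutyl)-2-oxo-2,5-dihydro-1H-pyrrol-3-yl]-2-{2-[(1R,2R,4aS)-1,2,5,5-tetramethyl-1,2,3,4,4a,5,6,7-octahydronaphthalen-1-yl]ethyl}pentyl hydrogen sulfate (target)
Conditions: cold 0.1 M aq. HCl (1 equiv), 0 °C, extraction into n-BuOH/EtOAc, freeze-drying
Reagents that add atoms: none
Why: Simple protonation of a primary alkyl sulfate; short contact with cold dilute acid is below the threshold for sulfate hydrolysis or alkene migration.

## Compound list

1 | 3-methylcyclohex-2-en-1-one | CC1=CC(=O)CCC1 | starting material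
2 | [(3,3-dimethylcyclohex-1-en-1-yl)oxy]trimethylsilane | CC1(C)CCCC(O[Si](C)(C)C)=C1 | intermediate
3 | pent-1-en-3-one | CCC(=O)C=C | starting material
4 | (±)-3,3-dimethyl-2-(3-oxopentyl)cyclohexan-1-one | CCC(=O)CCC1C(=O)CCCC1(C)C | intermediate
5 | (±)-1,5,5-trimethyl-4,4a,5,6,7,8-hexahydronaphthalen-2(3H)-one | CC1=C2CCCC(C)(C)C2CCC1=O | intermediate
6 | (2R,4aS)-1,5,5-trimethyl-2,3,4,4a,5,6,7,8-octahydronaphthalen-2-ol | CC1=C2CCCC(C)(C)[C@@H]2CC[C@H]1O | intermediate
7 | (4aS)-1,5,5-trimethyl-4,4a,5,6,7,8-hexahydronaphthalen-2(3H)-one | CC1=C2CCCC(C)(C)[C@@H]2CCC1=O | intermediate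
8 | trimethyl{[(4aS)-1,5,5-trimethyl-3,4,4a,5,6,7-hexahydronaphthalen-2-yl]oxy}silane | CC1=C(O[Si](C)(C)C)CC[C@@H]2C1=CCCC2(C)C | intermediate
9 | 3-methylbutan-1-amine | CC(C)CCN | starting material
10 | 2,5-dimethoxy-2,5-dihydrofuran | COC1C=CC(OC)O1 | starting material
11 | 1-(3-methylbutyl)-1,5-dihydro-2H-pyrrol-2-one | CC(C)CCN1CC=CC1=O | intermediate
12 | (±)-trans-3,4-dibromo-1-(3-methylbutyl)pyrrolidin-2-one | CC(C)CCN1CC(Br)C(Br)C1=O | intermediate
13 | 3-bromo-1-(3-methylbutyl)-1,5-dihydro-2H-pyrrol-2-one | CC(C)CCN1CC=C(Br)C1=O | intermediate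
14 | (4S)-4-benzyl-1,3-oxazolidin-2-one | O=C1N[C@@H](Cc2ccccc2)CO1 | starting material
15 | pent-4-enoyl chloride | C=CCCC(=O)Cl | starting material
16 | (4S)-4-benzyl-3-(pent-4-enoyl)-1,3-oxazolidin-2-one | C=CCCC(=O)N1[C@@H](Cc2ccccc2)COC1=O | intermediate
17 | tert-butyl bromoacetate | CC(C)(C)OC(=O)CBr | starting material
18 | tert-butyl (3R)-3-{[(4S)-4-benzyl-2-oxo-1,3-oxazolidin-3-yl]carbonyl}hex-5-enoate | C=CC[C@H](CC(=O)OC(C)(C)C)C(=O)N1[C@@H](Cc2ccccc2)COC1=O | intermediate
19 | (2R)-2-(prop-2-en-1-yl)butane-1,4-diol | C=CC[C@H](CCO)CO | intermediate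
20 | B-alkyl-9-BBN from 19, both hydroxyl groups bound as 9-BBN borinates | B1(CCC[C@H](CCOB2C3CCCC2CCC3)COB2C3CCCC2CCC3)C2CCCC1CCC2 | intermediate
21 | 3-[(4R)-6-hydroxy-4-(hydroxymethyl)hexyl]-1-(3-methylbutyl)-1,5-dihydro-2H-pyrrol-2-one | CC(C)CCN1CC=C(CCC[C@H](CCO)CO)C1=O | intermediate
22 | 3-{3-[(5R)-2-oxido-1,3,2-dioxathiepan-5-yl]propyl}-1-(3-methylbutyl)-1,5-dihydro-2H-pyrrol-2-one (both configurations at sulfur) | CC(C)CCN1CC=C(CCC[C@H]2COS(=O)OCC2)C1=O | intermediate
23 | 3-{3-[(5R)-2,2-dioxido-1,3,2-dioxathiepan-5-yl]propyl}-1-(3-methylbutyl)-1,5-dihydro-2H-pyrrol-2-one | CC(C)CCN1CC=C(CCC[C@H]2COS(=O)(=O)OCC2)C1=O | intermediate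
24 | lithium (4aS)-1,5,5-trimethyl-3,4,4a,5,6,7-hexahydronaphthalen-2-olate | [Li+].CC1=C([O-])CC[C@@H]2C1=CCCC2(C)C | intermediate
25 | lithium sulfate of the C8 ketone (9S by CIP, chain on the face of H-5) | [Li+].CC(C)CCN1CC=C(CCC[C@H](CC[C@@]2(C)C3=CCCC(C)(C)[C@@H]3CCC2=O)COS(=O)(=O)[O-])C1=O | intermediate
26 | lithium sulfate of the C8 methylidene compound | [Li+].CC(C)CCN1CC=C(CCC[C@H](CC[C@@]2(C)C3=CCCC(C)(C)[C@@H]3CCC2=C)COS(=O)(=O)[O-])C1=O | intermediate
27 | lithium salt of the target | [Li+].CC(C)CCN1CC=C(CCC[C@H](CC[C@@]2(C)C3=CCCC(C)(C)[C@@H]3CC[C@H]2C)COS(=O)(=O)[O-])C1=O | intermediate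
28 | CNP0218721.1, free hydrogen sulfate (5S,8R,9R,13R in the locants used here) | CC(C)CCN1CC=C(CCC[C@H](CC[C@@]2(C)C3=CCCC(C)(C)[C@@H]3CC[C@H]2C)COS(=O)(=O)O)C1=O | target

## Counts

- Total step count: 17.
- Longest linear sequence: 10 steps (steps 1–6, then 14–17).

## The three steps most likely to fail

**Step 14 (labelled step).** Three processes can go wrong:
- O-alkylation of the dienolate by the hard sulfate electrophile.
- Competing attack at the branched CH2O carbon.
- Proton transfer between the dienolate and the lactam, followed by self-alkylation of the chain fragment.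

The fallback sets out from 23 and 24 and comes back at 25. The cyclic sulfate 23 is first opened with LiI in THF/acetone at its unbranched carbon, a known halide opening of cyclic sulfates. This gives lithium (2R)-2-(2-iodoethyl)-5-[1-(3-methylbutyl)-2-oxo-2,5-dihydro-1H-pyrrol-3-yl]pentyl sulfate F1. The soft primary iodide then alkylates 24 in THF/DMPU in the classical deconjugative manner and delivers 25.

**Step 16.** Three processes can go wrong:
- Sluggish hydrogen uptake at the hindered methylidene group.
- Migration of the exocyclic double bond into the ring.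
- Loss of chemoselectivity against the lactam alkene once a more active catalyst is used.

The fallback sets out from 26 and comes back at 27.
- 9-BBN adds only to the 1,1-disubstituted alkene, from the face opposite the axial chain, to give the C17 borane F2.
- NaBO3 oxidises it to the C17 primary alcohol F3.
- PPh3, I2 and imidazole (Appel-type iodination) give the C17 primary iodide F4.
- Bu3SnH/AIBN removes the iodine to give 27.

**Step 4.** Two processes can go wrong:
- Insufficient rate difference between the two enantiomers.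
- Leakage through the substrate-controlled pathway, either of which erodes the enantiomeric purity at C5.

The fallback sets out from 5 and comes back at 6.
- Luche reduction (NaBH4, CeCl3, MeOH) gives the racemic alcohol with OH cis to H-4a, F5.
- A lipase (CAL-B or lipase PS) with vinyl acetate in MTBE acylates the R carbinol to the (2R,4aS) acetate F6, which is separated from the unreacted alcohol.
- K2CO3/MeOH releases 6.

## Further compounds

F1 | step 14 | lithium (2R)-2-(2-iodoethyl)-5-[1-(3-methylbutyl)-2-oxo-2,5-dihydro-1H-pyrrol-3-yl]pentyl sulfate | [Li+].CC(C)CCN1CC=C(CCC[C@H](CCI)COS(=O)(=O)[O-])C1=O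
F2 | step 16 | C17 B-alkyl-9-BBN derived from 26 | [Li+].CC(C)CCN1CC=C(CCC[C@H](CC[C@@]2(C)C3=CCCC(C)(C)[C@@H]3CC[C@H]2CB4C5CCCC4CCC5)COS(=O)(=O)[O-])C1=O
F3 | step 16 | C17 primary alcohol, lithium sulfate | [Li+].CC(C)CCN1CC=C(CCC[C@H](CC[C@@]2(C)C3=CCCC(C)(C)[C@@H]3CC[C@H]2CO)COS(=O)(=O)[O-])C1=O
F4 | step 16 | C17 primary iodide, lithium sulfate | [Li+].CC(C)CCN1CC=C(CCC[C@H](CC[C@@]2(C)C3=CCCC(C)(C)[C@@H]3CC[C@H]2CI)COS(=O)(=O)[O-])C1=O
F5 | step 4 | (±)-(2R*,4aS*)-1,5,5-trimethyl-2,3,4,4a,5,6,7,8-octahydronaphthalen-2-ol, racemate of 6 | CC1=C2CCCC(C)(C)C2CCC1O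
F6 | step 4 | (2R,4aS)-1,5,5-trimethyl-2,3,4,4a,5,6,7,8-octahydronaphthalen-2-yl acetate | CC1=C2CCCC(C)(C)[C@@H]2CC[C@H]1OC(C)=O
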